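**Retrosynthetic overview**
1. Enal last: Ar–CH=CH–CHO ⇒ aryl bromide 9 + (E)-3,3-diethoxypropenyl boronate 10 (Suzuki coupling, then acetal hydrolysis).
2. Benzodioxane ring (the only ring built, closed in the penultimate step): benzylic C–O bond ⇒ diol 8 by acid-triggered Boc loss and quinone-methide-type cyclisation; trans is set thermodynamically from the CH2OH-bearing centre.
3. C–C bond between the two sp3 carbons and the first stereocentre ⇒ D-proline cross-aldol of the lactol-masked aryloxyacetaldehyde 4 with Boc-syringaldehyde 7 (new donor class), then NaBH4.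
4. Lactol 4 ⇒ 5-bromo-o-vanillin 1 by O-alkylation and Baeyer–Villiger (CHO→OH); the substitution pattern of 1 fixes which oxygen carries the side-chain carbon.
5. Ring order: both arenes are bought; transient hemiacetal ring (4) → opened in the aldol/reduction → 1,4-benzodioxane ring (9).

Assumption: the target is the trans-(2S,3S) isomer exactly as encoded in the SMILES; 1, 2, 5, 6 and 10 are taken as catalogue compounds and D-proline is used only as catalyst.

**Step 1**
Reactants: 1, 5-bromo-2-hydroxy-3-methoxybenzaldehyde; 2, 2-bromo-1,1-diethoxyethane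
Product: 3, 5-bromo-2-(2,2-diethoxyethoxy)-3-methoxybenzaldehyde
Conditions: K2CO3, KI (cat.), DMF, 110 °C
Reagents that add atoms: 2-bromo-1,1-diethoxyethane (2), CCOC(CBr)OCC
Why: Williamson ether synthesis (SN2) on the only phenol; this oxygen is the one flanked by OMe and the future second oxygen, so the regiochemistry of the benzodioxane is fixed by the structure of 1, not by selectivity.

**Step 2**
Reactants: 3, 5-bromo-2-(2,2-diethoxyethoxy)-3-methoxybenzaldehyde
Product: 4, 7-bromo-5-methoxy-2,3-dihydro-1,4-benzodioxin-2-ol (racemic, labile hemiacetal; ring-closed form of 2-(4-bromo-2-hydroxy-6-methoxyphenoxy)acetaldehyde)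
Conditions: mCPBA, NaHCO3, CH2Cl2, 0 °C → rt; aq. Na2S2O3 quench; then 2 M HCl, THF, 45 °C
Reagents that add atoms: mCPBA, O=C(OO)c1cccc(Cl)c1 (the new phenolic O); water, O (the hemiacetal OH)
Why: Baeyer–Villiger (Dakin-type) oxidation in which the ortho-alkoxyaryl group migrates to give the aryl formate; aqueous acid then hydrolyses formate and acetal, and the new phenol closes onto the aldehyde as a six-membered lactol (the bicarbonate buffer keeps the acetal intact while peracid is present).

**Step 3**
Reactants: 5, syringaldehyde (4-hydroxy-3,5-dimethoxybenzaldehyde); 6, di-tert-butyl dicarbonate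
Product: 7, tert-butyl (4-formyl-2,6-dimethoxyphenyl) carbonate
Conditions: Boc2O, DMAP (cat.), i-Pr2NEt, CH2Cl2, rt
Reagents that add atoms: di-tert-butyl dicarbonate (6), CC(C)(C)OC(=O)OC(=O)OC(C)(C)C
Why: DMAP-catalysed O-acylation; the carbonate masks the acidic phenol, makes the aldehyde a better electrophile (electron-withdrawing para group), and is removed by the acid used in step 5.

**Step 4**
Reactants: 4, 7-bromo-5-methoxy-2,3-dihydro-1,4-benzodioxin-2-ol; 7, tert-butyl (4-formyl-2,6-dimethoxyphenyl) carbonate (3 equiv)
Product: 8, tert-butyl {4-[(1R,2S)-2-(4-bromo-2-hydroxy-6-methoxyphenoxy)-1,3-dihydroxypropyl]-2,6-dimethoxyphenyl} carbonate (anti-aldol isomer; the C1 epimer can be carried along if chiral HPLC shows the same C2 configuration, because C1 is re-set in step 5)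
Conditions: D-proline (30 mol%), DMF, 4 °C → rt, 48–72 h; then MeOH, NaBH4, 0 °C (one pot)
Reagents that add atoms: none (4 and 7 are both incorporated; NaBH4 adds only H)
Why: Proposed new method: lactol 4 opens to the 2-aryloxyacetaldehyde, which forms the (E)-enamine with D-proline; the carboxylic acid delivers 7 to one enamine face through the Houk–List hydrogen-bonded transition state (mirror image of the L-proline case), setting the aryloxy-bearing carbon; the adduct is trapped as its lactol by the neighbouring phenol, which blocks a second aldol and α-epimerisation, and NaBH4 then gives the diol with C2 = S (R at the aldehyde stage, a CIP change only); lactol masking keeps the free donor aldehyde low and so suppresses self-aldol. The closest known reaction is the proline-catalysed direct cross-aldol of α-alkoxy- or α-silyloxy-acetaldehyde donors; an α-aryloxy donor resting as a phenol lactol, paired with an aryl aldehyde acceptor, has not been shown.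

**Step 5**
Reactants: 8, the (1R,2S)-diol carbonate
Product: 9, [(2S,3S)-6-bromo-3-(4-hydroxy-3,5-dimethoxyphenyl)-8-methoxy-2,3-dihydro-1,4-benzodioxin-2-yl]methanol (trans)
Conditions: TFA/CH2Cl2 (1:9), 0.02 M, 0 °C → rt; then NaHCO3, MeOH/H2O (cleaves any trifluoroacetate)
Reagents that add atoms: none
Why: Acid-mediated SN1 etherification through the p-quinone methide/benzylic cation: TFA removes the aryl Boc group, the freed 4-hydroxy-3,5-dimethoxyphenyl ring ionises the benzylic C–OH, and the ortho phenol closes the six-membered ring (6-exo); reversible ionisation gives the thermodynamically favoured trans (diequatorial) isomer, so the aryl-bearing carbon becomes S under control of the fixed C2 (S) centre.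

**Step 6**
Reactants: 9, the bromo-benzodioxane; 10, (E)-2-(3,3-diethoxyprop-1-en-1-yl)-4,4,5,5-tetramethyl-1,3,2-dioxaborolane
Product: 11, Bilagrewin, (E)-3-[(2S,3S)-3-(4-hydroxy-3,5-dimethoxyphenyl)-2-(hydroxymethyl)-8-methoxy-2,3-dihydro-1,4-benzodioxin-6-yl]prop-2-enal
Conditions: XPhos Pd G3 (3 mol%), K3PO4, THF/H2O 4:1, 45 °C; then 1 M HCl, THF, rt
Reagents that add atoms: boronate 10, CCOC(OCC)/C=C/B1OC(C)(C)C(C)(C)O1; water, O (aldehyde oxygen from acetal hydrolysis)
Why: Suzuki–Miyaura coupling of the aryl bromide with the (E)-alkenyl boronate proceeds with retention of alkene geometry and tolerates the free phenol and alcohol; mild acetal hydrolysis then releases the (E)-enal without touching either stereocentre.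

**Compound list**
1 | 5-bromo-2-hydroxy-3-methoxybenzaldehyde | O=Cc1cc(Br)cc(OC)c1O | starting material
2 | 2-bromo-1,1-diethoxyethane | CCOC(CBr)OCC | starting material
3 | 5-bromo-2-(2,2-diethoxyethoxy)-3-methoxybenzaldehyde | O=Cc1cc(Br)cc(OC)c1OCC(OCC)OCC | intermediate
4 | 7-bromo-5-methoxy-2,3-dihydro-1,4-benzodioxin-2-ol | OC1COc2c(OC)cc(Br)cc2O1 | intermediate
5 | syringaldehyde | COc1cc(C=O)cc(OC)c1O | starting material
6 | di-tert-butyl dicarbonate | CC(C)(C)OC(=O)OC(=O)OC(C)(C)C | starting material
7 | tert-butyl (4-formyl-2,6-dimethoxyphenyl) carbonate | COc1cc(C=O)cc(OC)c1OC(=O)OC(C)(C)C | intermediate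
8 | tert-butyl {4-[(1R,2S)-2-(4-bromo-2-hydroxy-6-methoxyphenoxy)-1,3-dihydroxypropyl]-2,6-dimethoxyphenyl} carbonate | OC[C@H](Oc1c(O)cc(Br)cc1OC)[C@H](O)c1cc(OC)c(OC(=O)OC(C)(C)C)c(OC)c1 | intermediate
9 | [(2S,3S)-6-bromo-3-(4-hydroxy-3,5-dimethoxyphenyl)-8-methoxy-2,3-dihydro-1,4-benzodioxin-2-yl]methanol | COc1cc([C@@H]2Oc3cc(Br)cc(OC)c3O[C@H]2CO)cc(OC)c1O | intermediate
10 | (E)-2-(3,3-diethoxyprop-1-en-1-yl)-4,4,5,5-tetramethyl-1,3,2-dioxaborolane | CCOC(OCC)/C=C/B1OC(C)(C)C(C)(C)O1 | starting material
11 | Bilagrewin | COc1cc([C@@H]2Oc3cc(/C=C/C=O)cc(OC)c3O[C@H]2CO)cc(OC)c1O | target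

**Totals**
Total steps: 6. Longest linear sequence: 5 (steps 1, 2, 4, 5, 6).

**Steps most likely to fail**
1. Step 4 (proposed new aldol). Risks: the aryloxy enamine is less nucleophilic than alkoxy analogues, donor self-aldol may compete, and the ee at the aryloxy carbon is unproven. Fallback (known chemistry): set the stereochemistry by diarylprolinol silyl ether/H2O2 epoxidation of the protected sinapaldehyde, then NaBH4 to the trans-epoxy alcohol. Open it at the benzylic carbon with 2-(allyloxy)-5-bromo-3-methoxyphenol (from 1 by allylation and Baeyer–Villiger), silylate the primary OH, deallylate, and close the second C–O bond by intramolecular Mitsunobu reaction (inversion; catalyst enantiomer chosen accordingly). Deprotection rejoins the route at 9.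
2. Step 5 (acid cyclisation). Risks: incomplete trans selectivity, Friedel–Crafts oligomers, and erosion of the C2 centre if the cation loses the adjacent proton to an enol ether. Fallback: switch from the cationic to the anionic quinone-methide manifold. Convert the benzylic OH of 8 to the bromide (TMSBr, CH2Cl2, 0 °C), then treat with mild carbonate base so that Boc cleavage, phenoxide-driven quinone methide formation and intramolecular oxa-1,6-addition occur without a free carbocation.
3. Step 6 (late Suzuki coupling). Risks: Pd coupling in the presence of a free phenol on a base-sensitive p-hydroxybenzyl aryl ether. Fallback: install the C3 unit before ring closure. Couple 10 with 8 (Boc still on, no labile benzylic aryl ether yet) and let the TFA step of step 5, run with added water, hydrolyse the acetal, remove Boc and cyclise in one operation to give 11 directly.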